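Percent of the Q charged was the unit I worked in for your quick number, and in it I tested your hunch that slow Z spares X by keeping cZ low.

| flask | Q | Z | remark | time |
|---|---|---|---|---|
| oak | 0.010 M | 0.025 M | run made earlier |  |
| maple | 0.010 M | 0.013 M | run made earlier |  |
| birch | 0.010 M | 0.019 M | run made earlier |  |
| larch | 0.020 M | 0.025 M | run made earlier |  |
| eta | 0.010 M (in portions, 4, over 40 min) | 0.0250 M | first portion at the start, last at 40 min | 50 min |
| zeta | 0.010 M (fed, over 40 min) | 0.0250 M | all else is in the flask from the start; the feed brings no volume worth counting | 50 min |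
| alpha | 0.010 M | 0.0250 M (fed, over 40 min) | all else is in the flask from the start; the feed brings no volume worth counting | 50 min |
| epsilon | 0.010 M | 0.0250 M | everything together at the start | 50 min |

- oak (time / min: X / %, G / %): 10.0: 49.9, 11.0; 20.0: 55.8, 23.7; 30.0: 54.5, 32.4; 40.0: 50.9, 40.5; 50.0: 46.8, 47.3
- maple (time / min: X / %, G / %): 4.00: 20.3, 0.5; 8.00: 30.5, 3.1; 15.0: 41.0, 6.1; 25.0: 48.1, 10.2; 50.0: 54.4, 17.6
- birch (time / min: X / %, G / %): 10.0: 44.3, 7.2; 20.0: 53.0, 15.0; 30.0: 55.4, 22.1; 40.0: 55.4, 28.1; 50.0: 54.3, 33.1
- larch (time / min: X / %, G / %): 4.00: 30.4, 2.3; 8.00: 42.5, 6.7; 15.0: 50.3, 11.5; 25.0: 54.5, 16.9; 50.0: 55.7, 24.2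

(standard deviation of a reading: 0.3 percentage points)

- which flask leads in share of X in X plus G ("all alike" within 1.5 percentage points) (eta / zeta / alpha / epsilon / all alike)
- share of X in X plus G at the end, eta
- share of X in X plus G at the end, zeta
- share of X in X plus G at the end, alpha
- share of X in X plus G at the end, epsilon

- the numbers in the tables scatter with a standard deviation of 0.3 percentage points

I took both additions as second order. Q goes to X with cZ in its rate, and X goes to G with the same cZ in its rate, so cZ cancels from their ratio at any moment. That ratio, the rate to G over the rate to X, is s·cX/cu, where u is whatever part of the Q charged is neither X nor G. The runs agreed with this: oak at 20.0 min held 55.8% X and 23.7% G, and larch, on a different charge, held 55.7% and 24.2% at 50.0 min.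

At the X maximum the two rates are equal. Birch stood flat between 30.0 min and 40.0 min, so I read s, the selectivity factor, the second rate constant over the first, as u over X there: 0.352. Following the ratio as it drifts, with Q all present from the start, the share of X in X plus G comes out as a function of u and s: u^s minus u, divided by the product of the complements of s and u.

Alpha holds its Q from the start, so in this reckoning it stays on this path and lags. Its Z arrived on average 20.0 min late, so I read alpha as oak at 30.0 min. There u was 13.1%, and the path gave 63.6%. Epsilon is oak's last reading, 49.7%. Eta and zeta receive Q late, off this path, so I offered no number for them.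

The forecast gave eta 61%, zeta 63%, alpha 68% and epsilon 49.7%, with alpha leading: “Late dosing gives X less time to go on, and keeping Z low favours X, so alpha leads.” Its alpha stood higher than mine.

The flasks gave eta 58.9%, zeta 61.1%, alpha 64.2% and epsilon 50.0%, with alpha leading.

    Q + Z → E + J (k = 0.0149 M⁻¹ s⁻¹)
    Q + Z → X + J (k = 0.0910 M⁻¹ s⁻¹)
    Z + E → G + J (k = 0.0802 M⁻¹ s⁻¹)
    Z ⇌ L (K = 0.380, k = 6.08 × 10⁻⁴ s⁻¹)
    Z + X → G + J (k = 0.0239 M⁻¹ s⁻¹)

At 50.0 min alpha held Q 10% and E 4.35%, so u was 14.4%, and s gave a share of 65.2% against the simulated 64.2%. The neighbouring flask was alpha with Z cut to 0.0063 M. It ended with Q 61% and E 4.47%, so u was 65.9%, and s gave 92.5%. That neighbour ended with X 31.3% and a share of 91.6%.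

The runs were computed on assumed constants.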